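**Retrosynthetic overview**
- Marchantinquinone ⇒ open-chain tetraol with ring C as a 2-fluorohydroquinone and rings B and D as free phenols. The 18-membered ring is closed last by a biomimetic oxidative phenol C–O coupling: hydroquinone → quinone, then the ring D phenoxide displaces fluoride. Macrocycle and quinone appear in one operation.
- Tetraol ⇒ tetramethyl ether ⇒ (hydrogenation) an alkyne/stilbene diaryl ether.
- Ring A–O–ring B ether ⇒ Ullmann coupling of a ring C–A bromotolane with a ring B–D stilbene phenol.
- Bromotolane ⇒ Sonogashira coupling of 2-fluoro-3-iodo-1,4-dimethoxybenzene (ortho-lithiation/iodination) with 1-bromo-4-ethynylbenzene; stilbene phenol ⇒ Horner–Wadsworth–Emmons olefination of isovanillin.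
- Ring order: the four six-membered rings are bought; the macrocycle is the only ring made and is formed in the final step.

Assumption: the SMILES has no stereodescriptor and the molecule has no stereogenic element that is stable at room temperature, so the target is prepared as the single achiral compound drawn and no stereocentre has to be set.

**Step 1**
Reactants: 1 2-fluoro-1,4-dimethoxybenzene
Product: 3 2-fluoro-3-iodo-1,4-dimethoxybenzene, via aryllithium 2 (not isolated)
Conditions: n-BuLi (1.05 equiv), THF, −78 °C, 1 h; I2 (1.1 equiv) in THF, −78 °C to rt; aq. Na2S2O3 work-up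
Reagents that add atoms: iodine, [I][I]; n-butyllithium, [Li]CCCC (supplies the lithium of 2 only)
Why: Directed ortho-metalation, in which the C–H flanked by F and OMe is the most acidic site and is lithiated at −78 °C (below the temperature of LiF loss to a benzyne) before iodine traps the aryllithium.

**Step 2**
Reactants: 3 2-fluoro-3-iodo-1,4-dimethoxybenzene, 4 1-bromo-4-ethynylbenzene
Product: 5 2-[(4-bromophenyl)ethynyl]-3-fluoro-1,4-dimethoxybenzene
Conditions: PdCl2(PPh3)2 (3 mol%), CuI (5 mol%), Et3N/THF 1:1, degassed, 40 °C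
Reagents that add atoms: none
Why: Sonogashira coupling, in which zerovalent palladium inserts into the C–I bond far faster than into the C–Br bond of 4 or 5, so the bromide is kept for step 4.

**Step 3**
Reactants: 6 isovanillin (3-hydroxy-4-methoxybenzaldehyde), 7 diethyl (3-methoxybenzyl)phosphonate
Product: 8 (E)-2-methoxy-5-[2-(3-methoxyphenyl)ethenyl]phenol
Conditions: KOtBu (2.3 equiv), DMF, 0 °C to rt; aq. HCl work-up
Reagents that add atoms: none
Why: Horner–Wadsworth–Emmons olefination run on the phenoxide (the O⁻ is meta to the aldehyde and barely deactivates it), giving the E-stilbene; the alkene geometry is of no consequence because the bond is saturated in step 5.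

**Step 4**
Reactants: 5 2-[(4-bromophenyl)ethynyl]-3-fluoro-1,4-dimethoxybenzene, 8 (E)-2-methoxy-5-[2-(3-methoxyphenyl)ethenyl]phenol
Product: 9 2-fluoro-1,4-dimethoxy-3-[(4-{2-methoxy-5-[(E)-2-(3-methoxyphenyl)ethenyl]phenoxy}phenyl)ethynyl]benzene
Conditions: CuI (10 mol%), N,N-dimethylglycine hydrochloride (30 mol%), Cs2CO3 (2 equiv), dioxane, 100 °C, 24 h
Reagents that add atoms: none
Why: Ligand-accelerated Ullmann diaryl ether synthesis between an aryl bromide and an ortho-methoxyphenol; the aryl fluoride, internal alkyne and stilbene do not react with the copper catalyst.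

**Step 5**
Reactants: 9 the alkyne/stilbene diaryl ether
Product: 10 2-fluoro-1,4-dimethoxy-3-[2-(4-{2-methoxy-5-[2-(3-methoxyphenyl)ethyl]phenoxy}phenyl)ethyl]benzene
Conditions: H2 (1 atm), 10% Pd/C, EtOAc/EtOH 1:1, rt
Reagents that add atoms: none
Why: Heterogeneous catalytic hydrogenation takes up three equivalents of H2 to turn the alkyne and the alkene into the two CH2CH2 bridges, while Ar–F, Ar–OMe and the diaryl ether are inert.

**Step 6**
Reactants: 10 the tetramethyl ether
Product: 11 2-fluoro-3-[2-(4-{2-hydroxy-5-[2-(3-hydroxyphenyl)ethyl]phenoxy}phenyl)ethyl]benzene-1,4-diol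
Conditions: BBr3 (6 equiv), CH2Cl2, −78 °C to rt; H2O quench, aq. Na2S2O4 wash, under Ar
Reagents that add atoms: none
Why: Lewis-acid ether cleavage (BBr3 demethylation) removes all four methyl groups by bromide attack at CH3, whereas the diaryl ether and the aryl fluoride offer no sp3 carbon and survive.

**Step 7**
Reactants: 11 the fluorohydroquinone tetraol
Product: 13 marchantinquinone, via fluoroquinone 12 (not isolated)
Conditions: Ag2O (1.5 equiv), Na2SO4, MeCN, rt, 20 min, filter through Celite; filtrate added by syringe pump (10 h) to Cs2CO3 (3 equiv), DMF, rt, final 1 mM; AcOH quench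
Reagents that add atoms: none
Why: Proposed new method: a biomimetic oxidative phenol C–O coupling run as a two-electron sequence, in which Ag2O dehydrogenates only the hydroquinone ring C (much easier to oxidise than the two phenols) to the 3-alkyl-2-fluoro-1,4-benzoquinone 12, whose C–F carbon is a vinylogous acyl fluoride, so the ring D phenoxide adds there and expels fluoride (addition–elimination) to close the 18-membered ring directly at the quinone oxidation level; fluorine fixes the coupling site that an unsubstituted quinone would not respect, high dilution suppresses oligomers, and the ring B phenoxide cannot reach the same carbon without forming a strained 12-membered paracyclophane; the closest known reaction types are the intermolecular displacement of halide from 2-halo-3-alkyl-1,4-quinones by phenoxides and SNAr macro-etherification.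

**Compound list**
1 | 2-fluoro-1,4-dimethoxybenzene | COc1ccc(OC)c(F)c1 | starting material
2 | (2-fluoro-3,6-dimethoxyphenyl)lithium | COc1ccc(OC)c([Li])c1F | intermediate
3 | 2-fluoro-3-iodo-1,4-dimethoxybenzene | COc1ccc(OC)c(I)c1F | intermediate
4 | 1-bromo-4-ethynylbenzene | C#Cc1ccc(Br)cc1 | starting material
5 | 2-[(4-bromophenyl)ethynyl]-3-fluoro-1,4-dimethoxybenzene | COc1ccc(OC)c(C#Cc2ccc(Br)cc2)c1F | intermediate
6 | isovanillin (3-hydroxy-4-methoxybenzaldehyde) | COc1ccc(C=O)cc1O | starting material
7 | diethyl (3-methoxybenzyl)phosphonate | CCOP(=O)(Cc1cccc(OC)c1)OCC | starting material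
8 | (E)-2-methoxy-5-[2-(3-methoxyphenyl)ethenyl]phenol | COc1ccc(/C=C/c2cccc(OC)c2)cc1O | intermediate
9 | 2-fluoro-1,4-dimethoxy-3-[(4-{2-methoxy-5-[(E)-2-(3-methoxyphenyl)ethenyl]phenoxy}phenyl)ethynyl]benzene | COc1ccc(/C=C/c2cccc(OC)c2)cc1Oc1ccc(C#Cc2c(F)c(OC)ccc2OC)cc1 | intermediate
10 | 2-fluoro-1,4-dimethoxy-3-[2-(4-{2-methoxy-5-[2-(3-methoxyphenyl)ethyl]phenoxy}phenyl)ethyl]benzene | COc1ccc(CCc2cccc(OC)c2)cc1Oc1ccc(CCc2c(F)c(OC)ccc2OC)cc1 | intermediate
11 | 2-fluoro-3-[2-(4-{2-hydroxy-5-[2-(3-hydroxyphenyl)ethyl]phenoxy}phenyl)ethyl]benzene-1,4-diol | Oc1ccc(CCc2cccc(O)c2)cc1Oc1ccc(CCc2c(F)c(O)ccc2O)cc1 | intermediate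
12 | 2-fluoro-3-[2-(4-{2-hydroxy-5-[2-(3-hydroxyphenyl)ethyl]phenoxy}phenyl)ethyl]-1,4-benzoquinone | Oc1ccc(CCc2cccc(O)c2)cc1Oc1ccc(CCC2=C(F)C(=O)C=CC2=O)cc1 | intermediate
13 | marchantinquinone | O=C1C=CC(=O)C2=C1CCc1ccc(cc1)Oc1cc(ccc1O)CCc1cccc(c1)O2 | target

**Step count**
Total: 7 steps. Longest linear sequence: 6 steps (1 → 3 → 5 → 9 → 10 → 11 → 13, i.e. steps 1, 2, 4, 5, 6, 7).

**Three steps most likely to fail, with fallbacks**

Step 7 (oxidative macro-etherification). The risks are base-induced decay of the alkyl quinone (quinone methide tautomer, electron transfer from phenoxides), attack at the unsubstituted quinone carbons, and oligomers. The fallback sets out from 11 and comes back at 13, and replaces the free phenoxide made with stoichiometric base by a neutral fluoride-relay silyl-ether substitution. Compound 11 is oxidised with Ag2O as before, but fluoroquinone 12 is isolated. Both phenols are silylated with N,O-bis(trimethylsilyl)acetamide in CH2Cl2 to give the quinone bis(trimethylsilyl) ether F1. F1 is added slowly to catalytic Bu4N[Ph3SiF2] in MeCN at 1 mM. Fluoride unmasks a phenoxide only in catalytic amount, and each ring closure releases the fluoride that starts the next one. This gives ring B O-trimethylsilyl marchantinquinone F2, whose silyl ether is hydrolysed on aqueous citric acid work-up to 13.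

Step 4 (Ullmann coupling of a hindered ortho-methoxyphenol in the presence of an alkyne). The fallback sets out from 8 (and uses 3) and comes back at 9. It forms the diaryl ether by SNAr on an activated fluoride and builds the two-carbon bridge afterwards, so compound 5 is not needed. Compound 8 and 4-fluorobenzaldehyde (K2CO3, DMF, 120 °C) give 4-{2-methoxy-5-[(E)-2-(3-methoxyphenyl)ethenyl]phenoxy}benzaldehyde F3. Ohira–Bestmann homologation with dimethyl (1-diazo-2-oxopropyl)phosphonate (K2CO3, MeOH) gives 1-ethynyl-4-{2-methoxy-5-[(E)-2-(3-methoxyphenyl)ethenyl]phenoxy}benzene F4. Sonogashira coupling of F4 with iodide 3 (PdCl2(PPh3)2, CuI, Et3N) gives 9.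

Step 2 (Sonogashira coupling of a hindered, electron-rich aryl iodide with an alkyne that also carries a bromide). The fallback sets out from 1 (through aryllithium 2) and comes back at 10. It makes the ring C–ring A bond by carbonyl olefination instead of palladium coupling. Aryllithium 2 is quenched with DMF (aq. HCl work-up) to give 2-fluoro-3,6-dimethoxybenzaldehyde F5. Horner–Wadsworth–Emmons olefination with diethyl (4-bromobenzyl)phosphonate (KOtBu, THF) gives 2-[(E)-2-(4-bromophenyl)ethenyl]-3-fluoro-1,4-dimethoxybenzene F6. Ullmann coupling of F6 with 8 under the step 4 conditions gives the bis-stilbene diaryl ether F7. Hydrogenation of F7 under the step 5 conditions gives 10.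

**Further compounds**
F1 | step 7 | bis(trimethylsilyl) ether of fluoroquinone 12 | C[Si](C)(C)Oc1ccc(CCc2cccc(O[Si](C)(C)C)c2)cc1Oc1ccc(CCC2=C(F)C(=O)C=CC2=O)cc1
F2 | step 7 | ring B O-trimethylsilyl marchantinquinone | O=C1C=CC(=O)C2=C1CCc1ccc(cc1)Oc1cc(ccc1O[Si](C)(C)C)CCc1cccc(c1)O2
F3 | step 4 | 4-{2-methoxy-5-[(E)-2-(3-methoxyphenyl)ethenyl]phenoxy}benzaldehyde | COc1ccc(/C=C/c2cccc(OC)c2)cc1Oc1ccc(C=O)cc1
F4 | step 4 | 1-ethynyl-4-{2-methoxy-5-[(E)-2-(3-methoxyphenyl)ethenyl]phenoxy}benzene | COc1ccc(/C=C/c2cccc(OC)c2)cc1Oc1ccc(C#C)cc1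
F5 | step 2 | 2-fluoro-3,6-dimethoxybenzaldehyde | COc1ccc(OC)c(C=O)c1F
F6 | step 2 | 2-[(E)-2-(4-bromophenyl)ethenyl]-3-fluoro-1,4-dimethoxybenzene | COc1ccc(OC)c(/C=C/c2ccc(Br)cc2)c1F
F7 | step 2 | 2-fluoro-1,4-dimethoxy-3-[(E)-2-(4-{2-methoxy-5-[(E)-2-(3-methoxyphenyl)ethenyl]phenoxy}phenyl)ethenyl]benzene | COc1ccc(/C=C/c2cccc(OC)c2)cc1Oc1ccc(/C=C/c2c(F)c(OC)ccc2OC)cc1
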